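(The data stem from a simulated flask for an exercise; the scatter is artificial.)

Count the Z first. At the end of the north-east run Z and L add up to 100% of the Z charged, while G and E stay close to zero, so Z is simply turning into L. If each L also takes one J, which no reading has yet tested, [Z] − [J] stays constant and J is the limiting reagent. L then has a ceiling, the charged [J] over the charged [Z]: 60.0%.

| setting | north-west | north-east | Sunday's | Saturday's |
|---|---|---|---|---|
| Z | 1.9 M | 1.9 M | 1.9 M | 1.9 M |
| J | 1.14 M | 1.14 M | 1.14 M | 1.14 M |
| X | 0.98 mM | 2.8 mM | 3.8 mM | 1.9 mM |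
| remark | run made earlier | run made earlier |  |  |
| time |  |  | 20 h | 20 h |

| run | time / h | Z / % | L / % | G / % | E / % |
|---|---|---|---|---|---|
| north-west | 1.00 | 98.3 | 2.0 | 0.3 | 0 |
| north-west | 3.00 | 95.6 | 4.3 | 0 | 0 |
| north-west | 6.00 | 91.8 | 8.6 | 0 | 0.3 |
| north-west | 8.00 | 88.7 | 11.1 | 0 | 0.4 |
| north-west | 12.0 | 83.7 | 16.5 | 0.3 | 0.1 |
| north-west | 15.0 | 80.6 | 20.4 | 0 | 0 |
| north-west | 20.0 | 74.0 | 26.7 | 0.3 | 0.5 |
| north-east | 1.00 | 95.8 | 4.6 | 0 | 0.2 |
| north-east | 3.00 | 88.0 | 11.8 | 0 | 0.4 |
| north-east | 6.00 | 77.6 | 22.9 | 0.1 | 0 |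
| north-east | 8.00 | 70.4 | 29.2 | 0 | 0 |
| north-east | 12.0 | 59.3 | 41.1 | 0.4 | 0.3 |
| north-east | 15.0 | 52.3 | 47.6 | 0 | 0.7 |
| north-east | 20.0 | 44.7 | 55.3 | 0 | 0.7 |

(standard deviation of a reading: 0.3 percentage points)



- which of these there is most of at the end, counted by the Z in it, Sunday's (L / Z / E / G)
- which of these there is most of at the end, counted by the Z in it, Saturday's (L / Z / E / G)
- how much there is at the end of the one of these that leads, in percent of the Z charged: Sunday's
- how much there is at the end of the one of these that leads, in percent of the Z charged: Saturday's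

A first guess, then: both new flasks end at the ceiling. But a ceiling is not a yield, since you still have to reach it in 20 h.

Catalyst and time seem to trade. The north-west run shows L 26.7% at 20 h, and the same [X] times time on the north-east run is 7.00 h, where L lies between 22.9% and 29.2%. So read each new flask on the north-east clock. Saturday's 20 h becomes 13.6 h, where L lies between 41.1% and 47.6% and Z between 59.3% and 52.3%. The first guess fails there: on this clock Saturday's ends below the ceiling with Z ahead.

Sunday's becomes 27.1 h, past the last reading. Carrying the last slope onward gives L 66.3%, more than the ceiling. Is the ceiling real, though? In the north-east run, the Z present fell by 0.0421 h⁻¹ early on but by 0.0314 h⁻¹ late, less per unit of Z. So falling [Z] does not account for the slowing, and falling [J] fits it. I expect Sunday's L just under the ceiling.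

The forecast gives L leading Sunday's at 59% and Z leading Saturday's at 55.6%, noting: “The north-east run's late slowdown (15–20 h, L about 55) fits J running out.”

The flasks give L at 59.3% on Sunday's and Z at 55.4% on Saturday's.

    Q → X + L (k = 15.0 min⁻¹)
    D → Q (k = 89.0 min⁻¹)
    Z + X ⇌ G (K = 25.0 M⁻¹, k = 1.10 M⁻¹ min⁻¹)
    G → E (k = 0.900 min⁻¹)
    J + E → D (k = 1.90 M⁻¹ min⁻¹)

In Sunday's flask at 10.0 h, with 25.9% of the J left, the catalyst was spread over X 23.4%, G 28.7%, E 45.9%, Q 1.72% and D 0.290% of its charge, and the step from J + E to D was still running. By 20.0 h J was down to 1.14%, E had become the resting state with 94.3% of the catalyst, and L stood at 59.3%, under the ceiling. Saturday's flask still held 26% of its J then, with L at 44.5%. The flask like Sunday's but charged with 0.68 M of J has a ceiling of 35.8%, and at 20.0 h it holds L 35.7%.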